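Product on Sunday's run reads 4.1% at 8.00 min and 23.7% at 80.0 min, and those readings give a ladder of times.

| setting | Sunday's | south | east |
|---|---|---|---|
| starting material | 0.020 M | 0.020 M | 0.020 M |
| partner | 0.83 equiv | 1.80 equiv | 1.20 equiv |
| free catalyst | 0.1 mol% | 0.1 mol% | 0.1 mol% |
| remark | run made earlier |  |  |
| time |  | 80 min | 80 min |

Sunday's run (percent of the starting material charged)

| time / min | catalyst intermediate B / % | catalyst intermediate C / % | starting material / % | product / % |
|---|---|---|---|---|
| 8.00 | 1.2 | 1.5 | 94.6 | 4.1 |
| 20.0 | 0 | 0.2 | 91.5 | 10.2 |
| 40.0 | 0.6 | 0 | 83.5 | 16.7 |
| 60.0 | 0 | 0.1 | 77.5 | 20.8 |
| 80.0 | 0.4 | 1.2 | 75.0 | 23.7 |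

(scatter of a reading: 1 percentage point)

* which of these there is most of at the end, counted by the starting material in it, south (product / starting material / catalyst intermediate C / catalyst intermediate B)
* which of these there is most of at the end, counted by the starting material in it, east (product / starting material / catalyst intermediate C / catalyst intermediate B)
* final amount of the leader among these, as a percentage of the starting material charged, in south
* final amount of the leader among these, as a percentage of the starting material charged, in east

- a reading or a percentage of product counts all its forms, free or not

The fastest rung is the catalyst's round. Sunday's opening product reading means one turnover takes about 0.195 min. Catalyst intermediates B and C hold 0.1 mol% of the starting material at the very top, against a scatter of 1 percentage point, so their readings are noise and the round sits in quasi-steady state. The next rung is the fading of the rate: Sunday's product rate drops by a factor of 3.53 over the run, a decay time near 63.4 min. The slowest rung is the starting material's own lifetime at the opening rate, 195 min. Turnover is far quicker than the fading, and the fading is quicker than the consumption of starting material, so the rate falls long before the starting material runs down: Sunday's run still reads 75.0% at 80.0 min.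

Sunday's run varies no charge, so it shows the order neither in starting material nor in partner. As an assumption of my own, the fractional loss rate of starting material is taken as proportional to the partner charge, with the same fading in flasks of equal loading at equal time; dividing the rates of two such flasks, the time history drops out. Sunday's last reading then gives 0.347 per equivalent for S, the logarithmic conversion per equivalent: the logarithm of charged over remaining starting material divided by equivalents of partner. My own reckoning leaves 53.6% of the starting material in south and 66.0% in east. The forecast also has starting material leading, but stands a little higher, at 57% in south and 68% in east, since “uncertainty leans towards more starting material remaining”.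

The flasks end with starting material leading, at 59.7% in south and 68.1% in east.

    catalyst intermediate B → released group + catalyst intermediate C (k = 94.0 min⁻¹)
    starting material + catalyst intermediate A ⇌ catalyst intermediate B (K = 50.0 L mol⁻¹, k = 73000 L mol⁻¹ min⁻¹)
    crystals ⇌ product, rate k3*(cs3 - [product]) while solid is left; crystals form when [product] > cs3 (solubility = 0.280 mM, k = 0.0610 min⁻¹)
    catalyst intermediate C ⇌ free catalyst + product (K = 0.00380 M, k = 14.0 min⁻¹)
    partner → decomposed reagent (k = 0.00810 min⁻¹)
    partner + free catalyst → catalyst intermediate A (k = 710 L mol⁻¹ min⁻¹)
    2 free catalyst → spent catalyst (k = 420 L mol⁻¹ min⁻¹)

At the end, south still has 36.5% of its partner free, and 0.0148 M of decomposed reagent has formed. South's S comes to 0.286 per equivalent, lower than Sunday's reading. A neighbour of south charged with 4.50 equiv of partner is reckoned by Sunday's S at 21.0% starting material, but it holds 42.3%, with product leading, and its S is 0.191 per equivalent.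

The numbers in the tables were computed on assumed constants.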